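**Retrosynthetic overview**
1. Last step: hydrogenolysis of five benzyl ethers. Before it, the C2–CH2 bond (chromone numbering) is cut between a 2-arylethylzinc reagent and a 2-chloro-γ-pyrone that is generated in the same flask.
2. Key step: three-component union of a cyclitol silyl enol ether, 3,3-dichloroacryloyl chloride and the alkylzinc; C4–C4a (acylation), O1–C2 (ring closure) and C2–CH2 (Negishi coupling) form in one operation.
3. Enabling feature: the γ-pyrone ring (O1, C2, C3, C4, C4a, C8a) is a vinylogous ester. C2 is a vinylogous acyl carbon (O1–C2=C3–C4=O), so it can be carried as CCl2 and then C–Cl (vinylogous acid chloride); O1/C8a/C4a are the enol of a cyclohexanone, so the ring ketone supplies O1.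
4. The carbocycle with all four stereocentres comes from methyl α-D-glucopyranoside by Ferrier carbocyclisation: glucose C4, C3, C2 become C8, C7, C6; C1 becomes C5 (new centre); C5 becomes C8a; C6 becomes C4a.
5. Ring order: arene (bought), cyclohexanone (step 3), γ-pyrone (step 8).

Key step: step 8

Remark: chromone numbering is used for the bicyclic core and its precursors; 3,3-dichloroacryloyl chloride and 2-(3-hydroxy-4-methoxyphenyl)ethanol are assumed to be purchasable (the former is otherwise available from 3,3-dichloroacrylic acid and oxalyl chloride).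

**Route**

Step 1
Reactants: 1 methyl α-D-glucopyranoside
Product: 2 methyl 6-deoxy-6-iodo-α-D-glucopyranoside
Conditions: I2, PPh3, imidazole, THF, 65 °C
Reagents that add atoms: iodine, II
Why: Garegg–Samuelsson (Appel-type) iodination should be selective for the unhindered primary C6–OH of the free glycoside, and no stereocentre is touched.

Step 2
Reactants: 2 methyl 6-deoxy-6-iodo-α-D-glucopyranoside
Product: 3 methyl 2,3,4-tri-O-benzyl-6-deoxy-α-D-xylo-hex-5-enopyranoside
Conditions: BnBr, NaH, DMF, 0 °C → rt
Reagents that add atoms: benzyl bromide, BrCc1ccccc1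
Why: Williamson benzylation of the three secondary hydroxyls and E2 dehydroiodination of the primary iodide by excess base should occur in the same pot to give the exocyclic enol ether (benzyl bromide is present before the base so that etherification outpaces 3,6-anhydride formation); sugar C2–C4 are unaffected.

Step 3
Reactants: 3 methyl 2,3,4-tri-O-benzyl-6-deoxy-α-D-xylo-hex-5-enopyranoside
Product: 4 (2S,3R,4S,5S)-2,3,4-tris(benzyloxy)-5-hydroxycyclohexan-1-one
Conditions: Hg(OCOCF3)2 (cat.), acetone–H2O 2:1, rt
Reagents that add atoms: water, O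
Why: Ferrier carbocyclisation: hydroxymercuration of the enol ether, loss of methanol to the keto-aldehyde mercury enolate and intramolecular aldol through a chair transition state close the cyclohexanone and set the new carbinol centre (C5 of the target) with the hydroxyl axial, cis to the neighbouring benzyloxy group and trans to the next one, the usual major outcome in the gluco series; the minor C5 epimer is to be removed by chromatography.

Step 4
Reactants: 4 (2S,3R,4S,5S)-2,3,4-tris(benzyloxy)-5-hydroxycyclohexan-1-one
Product: 5 (2S,3R,4S,5S)-2,3,4,5-tetrakis(benzyloxy)cyclohexan-1-one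
Conditions: BnOC(=NH)CCl3, TfOH (cat.), CH2Cl2–cyclohexane, 0 °C → rt
Reagents that add atoms: benzyl 2,2,2-trichloroacetimidate, N=C(OCc1ccccc1)C(Cl)(Cl)Cl
Why: Acid-catalysed O-benzylation with the trichloroacetimidate avoids the base that would cause retro-aldol or β-elimination of the β-hydroxy ketone, and the carbinol C–O bond is not broken, so the configuration is retained.

Step 5
Reactants: 5 (2S,3R,4S,5S)-2,3,4,5-tetrakis(benzyloxy)cyclohexan-1-one
Product: 6 trimethyl{[(3S,4S,5R,6S)-3,4,5,6-tetrakis(benzyloxy)cyclohex-1-en-1-yl]oxy}silane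
Conditions: LDA, TMSCl (internal quench), THF, −78 °C; non-aqueous work-up, used crude
Reagents that add atoms: chlorotrimethylsilane, C[Si](C)(C)Cl
Why: Kinetic enolisation should remove a proton of the unhindered CH2 and not the one on the benzyloxy-bearing α-carbon, and immediate O-silylation traps the enolate before benzyloxide can be lost; the α-stereocentre is not enolised.

Step 6
Reactants: 7 2-(3-hydroxy-4-methoxyphenyl)ethanol
Product: 8 2-[3-(benzyloxy)-4-methoxyphenyl]ethanol
Conditions: BnBr, K2CO3, acetone, reflux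
Reagents that add atoms: benzyl bromide, BrCc1ccccc1
Why: Chemoselective Williamson etherification, since carbonate deprotonates only the phenol and the primary alcohol stays free.

Step 7
Reactants: 8 2-[3-(benzyloxy)-4-methoxyphenyl]ethanol
Product: 9 2-(benzyloxy)-4-(2-iodoethyl)-1-methoxybenzene
Conditions: I2, PPh3, imidazole, CH2Cl2, 0 °C → rt
Reagents that add atoms: iodine, II
Why: Appel iodination of the primary alcohol by SN2 displacement of the alkoxyphosphonium.

Step 8
Reactants: 6 trimethyl{[(3S,4S,5R,6S)-3,4,5,6-tetrakis(benzyloxy)cyclohex-1-en-1-yl]oxy}silane; 9 2-(benzyloxy)-4-(2-iodoethyl)-1-methoxybenzene; 10 3,3-dichloroprop-2-enoyl chloride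
Product: 14 (5S,6S,7R,8S)-5,6,7,8-tetrakis(benzyloxy)-2-{2-[3-(benzyloxy)-4-methoxyphenyl]ethyl}-5,6,7,8-tetrahydro-4H-chromen-4-one, via enolised acyl ketone 11 (not isolated), via 2-chloro-γ-pyrone 12 (not isolated), via alkylzinc iodide 13 (not isolated)
Conditions: (i) 6, 10, ZnCl2, CH2Cl2–Et2O, −40 → 0 °C, then i-Pr2NEt; (ii) THF, PdCl2(dppf) (cat.), 13 [from 9, Zn, LiCl, THF, 40 °C], rt → 40 °C; one flask
Reagents that add atoms: none
Why: Proposed new method: the closest known reaction types are the Lewis-acid (Mukaiyama-type) C-acylation of silyl enol ethers by β-heteroatom-substituted acryloyl chlorides followed by cyclisation to γ-pyrones, and the Negishi coupling of alkylzinc halides with β-chloro enones and 4-chlorocoumarins; new is their telescoping through a gem-dichloro linchpin that keeps exactly one chloride at C2 for the coupling. ZnCl2 activates the acid chloride of 10, the enol ether carbon C4a of 6 attacks it (C4–C4a bond, Me3SiCl lost) to give the enolised acyl ketone 11, whose ring-ketone oxygen adds to the CCl2 carbon and expels chloride (6-endo-trig addition–elimination, SNV), closing the γ-pyrone ring as the vinylogous acid chloride 12 and removing the acidic C4a–H before benzyloxide at C5 can be eliminated. Pd(0) then inserts into the activated C2–Cl bond of 12, and transmetalation with the alkylzinc iodide 13 and reductive elimination form the C2–CH2 bond, the wide-bite-angle dppf ligand favouring reductive elimination over β-hydride elimination. No stereocentre is formed, and C5–C8 should stay intact because no strong base is present at any stage (the γ-proton at C8 of the pyrone is not removed). The selectivities needed are C- over O-acylation (secured by the silyl enol ether/ZnCl2 pairing), the direction of annulation (fixed by the C4a=C8a position of the enol ether in 6 and by the fact that only the C8a oxygen can reach the CCl2 carbon in a six-membered ring) and coupling at C2 only (the single C–halogen bond left; organozinc reagents do not add to the pyrone carbonyl).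

Step 9
Reactants: 14 (5S,6S,7R,8S)-5,6,7,8-tetrakis(benzyloxy)-2-{2-[3-(benzyloxy)-4-methoxyphenyl]ethyl}-5,6,7,8-tetrahydro-4H-chromen-4-one
Product: 15 (5S,6S,7R,8S)-5,6,7,8-tetrahydroxy-2-[2-(3-hydroxy-4-methoxyphenyl)ethyl]-5,6,7,8-tetrahydro-4H-chromen-4-one
Conditions: H2 (1 atm), Pd(OH)2/C, EtOAc–MeOH, rt
Reagents that add atoms: none
Why: Catalytic hydrogenolysis should cleave the five O-benzyl bonds (four alkyl, one aryl) while the vinylogous-ester γ-pyrone ring, as in the debenzylation of benzyl-protected chromones and 4-pyranones, is not reduced at 1 atm; no stereocentre is touched.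

**Compound list**
1 | methyl α-D-glucopyranoside | CO[C@@H]1[C@H](O)[C@@H](O)[C@H](O)[C@@H](CO)O1 | starting material
2 | methyl 6-deoxy-6-iodo-α-D-glucopyranoside | CO[C@@H]1[C@H](O)[C@@H](O)[C@H](O)[C@@H](CI)O1 | intermediate
3 | methyl 2,3,4-tri-O-benzyl-6-deoxy-α-D-xylo-hex-5-enopyranoside | CO[C@@H]1[C@H](OCc2ccccc2)[C@@H](OCc2ccccc2)[C@H](OCc2ccccc2)C(=C)O1 | intermediate
4 | (2S,3R,4S,5S)-2,3,4-tris(benzyloxy)-5-hydroxycyclohexan-1-one | O=C1C[C@H](O)[C@H](OCc2ccccc2)[C@@H](OCc2ccccc2)[C@@H]1OCc1ccccc1 | intermediate
5 | (2S,3R,4S,5S)-2,3,4,5-tetrakis(benzyloxy)cyclohexan-1-one | O=C1C[C@H](OCc2ccccc2)[C@H](OCc2ccccc2)[C@@H](OCc2ccccc2)[C@@H]1OCc1ccccc1 | intermediate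
6 | trimethyl{[(3S,4S,5R,6S)-3,4,5,6-tetrakis(benzyloxy)cyclohex-1-en-1-yl]oxy}silane | C[Si](C)(C)OC1=C[C@H](OCc2ccccc2)[C@H](OCc2ccccc2)[C@@H](OCc2ccccc2)[C@@H]1OCc1ccccc1 | intermediate
7 | 2-(3-hydroxy-4-methoxyphenyl)ethanol | COc1ccc(CCO)cc1O | starting material
8 | 2-[3-(benzyloxy)-4-methoxyphenyl]ethanol | COc1ccc(CCO)cc1OCc1ccccc1 | intermediate
9 | 2-(benzyloxy)-4-(2-iodoethyl)-1-methoxybenzene | COc1ccc(CCI)cc1OCc1ccccc1 | intermediate
10 | 3,3-dichloroprop-2-enoyl chloride | O=C(Cl)C=C(Cl)Cl | starting material
11 | 3,3-dichloro-1-[(3S,4R,5S,6S)-3,4,5,6-tetrakis(benzyloxy)-2-hydroxycyclohex-1-en-1-yl]prop-2-en-1-one (enol form of the 2-acyl ketone) | OC1=C(C(=O)C=C(Cl)Cl)[C@H](OCc2ccccc2)[C@H](OCc2ccccc2)[C@@H](OCc2ccccc2)[C@@H]1OCc1ccccc1 | intermediate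
12 | (5S,6S,7R,8S)-5,6,7,8-tetrakis(benzyloxy)-2-chloro-5,6,7,8-tetrahydro-4H-chromen-4-one | Clc1cc(=O)c2c(o1)[C@@H](OCc1ccccc1)[C@H](OCc1ccccc1)[C@@H](OCc1ccccc1)[C@H]2OCc1ccccc1 | intermediate
13 | {2-[3-(benzyloxy)-4-methoxyphenyl]ethyl}zinc(II) iodide | COc1ccc(CC[Zn]I)cc1OCc1ccccc1 | intermediate
14 | (5S,6S,7R,8S)-5,6,7,8-tetrakis(benzyloxy)-2-{2-[3-(benzyloxy)-4-methoxyphenyl]ethyl}-5,6,7,8-tetrahydro-4H-chromen-4-one | COc1ccc(CCc2cc(=O)c3c(o2)[C@@H](OCc2ccccc2)[C@H](OCc2ccccc2)[C@@H](OCc2ccccc2)[C@H]3OCc2ccccc2)cc1OCc1ccccc1 | intermediate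
15 | (5S,6S,7R,8S)-5,6,7,8-tetrahydroxy-2-[2-(3-hydroxy-4-methoxyphenyl)ethyl]-5,6,7,8-tetrahydro-4H-chromen-4-one | COc1ccc(CCc2cc(=O)c3c(o2)[C@@H](O)[C@H](O)[C@@H](O)[C@H]3O)cc1O | target

**Step count**
Total: 9 steps. Longest linear sequence: 7 steps (steps 1–5, 8, 9).

**Steps most likely to fail**

Step 8 (Proposed new method). What may go wrong: elimination of benzyl alcohol from the enolised acyl ketone in competition with ring closure, Lewis-acid ionisation of the allylic C5–O bond of the enol ether, loss of the vinylogous acid chloride before it is coupled, and β-hydride elimination at palladium. The fallback uses known chemistry, sets out from 6 and comes back at 14. Commercial 3-(benzyloxy)-4-methoxybenzyl alcohol is converted with PBr3 into 3-(benzyloxy)-4-methoxybenzyl bromide F1. F1 alkylates the lithium dienolate of commercial 2,2,6-trimethyl-4H-1,3-dioxin-4-one (LDA, THF–DMPU, −78 °C) at the exocyclic carbon to give 6-{2-[3-(benzyloxy)-4-methoxyphenyl]ethyl}-2,2-dimethyl-4H-1,3-dioxin-4-one F2. Heating F2 with 6 in toluene at 110 °C expels acetone and gives the acylketene 5-[3-(benzyloxy)-4-methoxyphenyl]pent-1-ene-1,3-dione F3, which adds across the enol ether double bond of 6 in a hetero-Diels–Alder reaction; loss of trimethylsilanol (TsOH on work-up) then gives 14.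

Step 5. What may go wrong: β-elimination of benzyloxide from the lithium enolate, or deprotonation on the benzyloxy-bearing side with loss of regiocontrol and epimerisation of that centre. The fallback sets out from 5 and comes back at 12, which is then taken through the coupling stage of step 8 to 14. Condensation of 5 with morpholine (PPTS cat., 4 Å molecular sieves, toluene) should give the less substituted enamine 4-[3,4,5,6-tetrakis(benzyloxy)cyclohex-1-en-1-yl]morpholine F4 (ring stereocentres as in 5) without strong base. Stork acylation of F4 with 10 (i-Pr2NEt, CH2Cl2, 0 °C) gives the enaminone 3,3-dichloro-1-[3,4,5,6-tetrakis(benzyloxy)-2-(morpholin-4-yl)cyclohex-1-en-1-yl]prop-2-en-1-one F5. Buffered hydrolysis (aq. AcOH–NaOAc) releases 11, and i-Pr2NEt closes it to 12, which is isolated and coupled with 13 under the palladium conditions of step 8.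

Step 9. What may go wrong: over-reduction of the pyrone C2=C3 bond, or hydrogenolysis of the C5–O and C8–O bonds, which are activated by the pyrone ring. The fallback sets out from 14 and arrives at 15: Lewis-acid debenzylation with BCl3 and pentamethylbenzene as benzyl-cation scavenger in CH2Cl2 at −78 °C, then methanol quench. No hydrogen and no metal surface are involved, the aryl methyl ether is expected to survive at this temperature, and no new compound lies on the way.

**Further compounds**
F1 | step 8 | 3-(benzyloxy)-4-methoxybenzyl bromide | COc1ccc(CBr)cc1OCc1ccccc1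
F2 | step 8 | 6-{2-[3-(benzyloxy)-4-methoxyphenyl]ethyl}-2,2-dimethyl-4H-1,3-dioxin-4-one | COc1ccc(CCC2=CC(=O)OC(C)(C)O2)cc1OCc1ccccc1
F3 | step 8 | 5-[3-(benzyloxy)-4-methoxyphenyl]pent-1-ene-1,3-dione | COc1ccc(CCC(=O)C=C=O)cc1OCc1ccccc1
F4 | step 5 | 4-[3,4,5,6-tetrakis(benzyloxy)cyclohex-1-en-1-yl]morpholine (ring stereocentres as in 5) | C1COCCN1C1=C[C@H](OCc2ccccc2)[C@H](OCc2ccccc2)[C@@H](OCc2ccccc2)[C@@H]1OCc1ccccc1
F5 | step 5 | 3,3-dichloro-1-[3,4,5,6-tetrakis(benzyloxy)-2-(morpholin-4-yl)cyclohex-1-en-1-yl]prop-2-en-1-one (ring stereocentres as in 5) | C1COCCN1C1=C(C(=O)C=C(Cl)Cl)[C@H](OCc2ccccc2)[C@H](OCc2ccccc2)[C@@H](OCc2ccccc2)[C@@H]1OCc1ccccc1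
F0 | step 9 | none | none
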